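## Retrosynthetic overview

1. Cut the all-E triene between its second and third carbons (Stille): a core E-vinylstannane plus the (2E,4E)-5-bromopentadienamide of 2-amino-3-hydroxycyclopentenone.
2. Cut the enamide C2–N bond: a 2-iodocyclohexenone plus (2E,4R)-2,4-dimethyloct-2-enamide (Evans methylation, Wittig).
3. Cyclohexenone ring: C2=C3 by intramolecular aldol condensation of a methyl ketone onto an α-quaternary aldehyde; this 1,5-keto-aldehyde comes from ozonolysis of a 1-methylcyclopentene (five- to six-ring expansion).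
4. Stereocentres: C5 from (R)-4-silyloxycyclopentenone (MeLi addition, oxidative transposition); C4 by acetylide addition anti to the silyloxy group, giving the cis-diol.
5. Ring order: the aminocyclopentenone ring is bought as cyclopentane-1,3-dione; the cyclopentene template is opened; the cyclohexenone is the only ring closed (step 17).

Assumption: the SMILES is read as the (4S,5R)-cis-diol with core positions C1 (C=O), C2 (C–N), C3 (=CH), C4 (C–OH, triene), C5 (CHOH), C6 (CH2); the (R)-silyloxycyclopentenone and glutaconaldehyde potassium salt are taken as catalogue items.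

## Route

**Upper amide (steps 1–6)**

Step 1
Reactants: 1 (R)-4-benzyloxazolidin-2-one; 2 hexanoyl chloride
Product: 3 (R)-4-benzyl-3-hexanoyloxazolidin-2-one
Conditions: Et3N, DMAP (cat.), CH2Cl2, 0 °C → rt
Reagents that add atoms: none
Why: DMAP-catalysed N-acylation (acyl transfer) attaches the hexanoyl chain to the Evans auxiliary without touching its stereocentre.

Step 2
Reactants: 3 (R)-4-benzyl-3-hexanoyloxazolidin-2-one
Product: 5 (R)-4-benzyl-3-[(R)-2-methylhexanoyl]oxazolidin-2-one, via sodium Z-enolate 4 (not isolated)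
Conditions: NaN(SiMe3)2, THF, −78 °C; then MeI, −78 °C
Reagents that add atoms: iodomethane, CI
Why: Evans asymmetric alkylation, in which the chelated Z-enolate is methylated on the face opposite the benzyl group, sets the (R)-methyl centre (dr about 10:1, minor isomer removed by chromatography).

Step 3
Reactants: 5 (R)-4-benzyl-3-[(R)-2-methylhexanoyl]oxazolidin-2-one
Product: 6 (R)-2-methylhexan-1-ol
Conditions: LiBH4, H2O (1 equiv), Et2O, 0 °C
Reagents that add atoms: none
Why: Reductive cleavage of the imide gives the primary alcohol and returns the auxiliary without epimerising the α-centre.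

Step 4
Reactants: 6 (R)-2-methylhexan-1-ol; 7 ethyl 2-(triphenylphosphoranylidene)propanoate
Product: 9 ethyl (2E,4R)-2,4-dimethyloct-2-enoate, via (R)-2-methylhexanal 8 (not isolated)
Conditions: PhI(OAc)2, TEMPO (10 mol %), CH2Cl2, rt; then 7, rt
Reagents that add atoms: none
Why: The neutral TEMPO/PhI(OAc)2 oxidation gives the epimerisable aldehyde, which the stabilised ylide traps in the same flask in an E-selective Wittig olefination (E:Z > 95:5).

Step 5
Reactants: 9 ethyl (2E,4R)-2,4-dimethyloct-2-enoate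
Product: 10 (2E,4R)-2,4-dimethyloct-2-enoic acid
Conditions: LiOH, THF/MeOH/H2O, rt; then 1 M HCl
Reagents that add atoms: lithium hydroxide, [Li+].[OH-]
Why: Ester saponification; aqueous hydroxide does not deprotonate the γ-centre, so configuration and olefin geometry are kept.

Step 6
Reactants: 10 (2E,4R)-2,4-dimethyloct-2-enoic acid
Product: 12 (2E,4R)-2,4-dimethyloct-2-enamide, via acyl imidazole 11 (not isolated)
Conditions: 1,1'-carbonyldiimidazole, THF, rt; then NH3 (7 M in MeOH), rt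
Reagents that add atoms: ammonia, N
Why: Carboxyl activation as the acyl imidazole followed by aminolysis gives the primary amide needed for the C–N coupling.

**Lower bromodienamide (steps 7–11)**

Step 7
Reactants: 13 cyclopentane-1,3-dione
Product: 14 2-(hydroxyimino)cyclopentane-1,3-dione
Conditions: NaNO2, aq. HCl, 0 °C
Reagents that add atoms: sodium nitrite, [Na+].[O-]N=O
Why: Electrophilic nitrosation of the enolised 1,3-dione at C2, followed by tautomerisation to the oxime.

Step 8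
Reactants: 14 2-(hydroxyimino)cyclopentane-1,3-dione
Product: 15 2-amino-3-hydroxycyclopent-2-en-1-one hydrochloride
Conditions: H2 (1 atm), Pd/C, HCl, MeOH, rt
Reagents that add atoms: hydrogen chloride, Cl
Why: Catalytic hydrogenation of the oxime gives the amine, trapped as the stable hydrochloride of the enaminone tautomer.

Step 9
Reactants: 16 glutaconaldehyde potassium salt
Product: 17 (2E,4E)-5-bromopenta-2,4-dienal
Conditions: PPh3, Br2, CH2Cl2, 0 °C; then 16, rt
Reagents that add atoms: bromine, BrBr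
Why: Deoxybromination: O-phosphonium activation of the dienolate oxygen and addition–elimination by bromide give the thermodynamically favoured E,E-bromodienal.

Step 10
Reactants: 17 (2E,4E)-5-bromopenta-2,4-dienal
Product: 18 (2E,4E)-5-bromopenta-2,4-dienoic acid
Conditions: NaClO2, NaH2PO4, 2-methylbut-2-ene, t-BuOH/H2O, rt
Reagents that add atoms: sodium chlorite, [Na+].[O-]Cl=O
Why: Pinnick oxidation converts the enal into the acid without affecting the vinyl bromide or the olefin geometry.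

Step 11
Reactants: 18 (2E,4E)-5-bromopenta-2,4-dienoic acid; 15 2-amino-3-hydroxycyclopent-2-en-1-one hydrochloride
Product: 20 (2E,4E)-5-bromo-N-(2-hydroxy-5-oxocyclopent-1-en-1-yl)penta-2,4-dienamide, via acid chloride 19 (not isolated)
Conditions: (COCl)2, DMF (cat.), CH2Cl2, 0 °C → rt; then 15, Et3N, CH2Cl2/DMF, 0 °C → rt
Reagents that add atoms: none
Why: Acid chloride formation and N-acylation give the amide; any O-acylated enol ester passes its acyl group on to nitrogen.

**Core and endgame (steps 12–22)**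

Step 12
Reactants: 21 (R)-4-[(tert-butyldimethylsilyl)oxy]cyclopent-2-en-1-one
Product: 22 (4R)-4-[(tert-butyldimethylsilyl)oxy]-1-methylcyclopent-2-en-1-ol (C1 epimers)
Conditions: MeLi, Et2O, −78 °C; aq. NH4Cl
Reagents that add atoms: methyllithium, [Li]C
Why: 1,2-Addition of methyllithium to the enone carbonyl at low temperature outruns enolisation, and the new carbinol centre is irrelevant because it becomes sp2 in the next step.

Step 13
Reactants: 22 (4R)-4-[(tert-butyldimethylsilyl)oxy]-1-methylcyclopent-2-en-1-ol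
Product: 23 (R)-5-[(tert-butyldimethylsilyl)oxy]-3-methylcyclopent-2-en-1-one
Conditions: pyridinium chlorochromate [C5H5NH][CrO3Cl], 4 Å MS, CH2Cl2, rt
Reagents that add atoms: pyridinium chlorochromate, [O-][Cr](=O)(=O)Cl.c1cc[nH+]cc1
Why: Babler–Dauben oxidative 1,3-transposition ([3,3]-shift of the tertiary allylic chromate, then oxidation) gives the 3-methyl enone and leaves the silyloxy stereocentre, now α' to the ketone, untouched.

Step 14
Reactants: 23 (R)-5-[(tert-butyldimethylsilyl)oxy]-3-methylcyclopent-2-en-1-one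
Product: 24 (1R,5R)-5-[(tert-butyldimethylsilyl)oxy]-3-methyl-1-[(trimethylsilyl)ethynyl]cyclopent-2-en-1-ol
Conditions: Me3SiC≡CH, n-BuLi, THF, −78 °C; then 23, −78 °C; aq. NH4Cl
Reagents that add atoms: ethynyltrimethylsilane, C#C[Si](C)(C)C
Why: 1,2-Addition of the weakly basic lithium acetylide occurs anti to the adjacent silyloxy group (steric and polar Felkin–Anh control), placing the new tertiary hydroxyl cis to it and setting the future C4 centre.

Step 15
Reactants: 24 (1R,5R)-5-[(tert-butyldimethylsilyl)oxy]-3-methyl-1-[(trimethylsilyl)ethynyl]cyclopent-2-en-1-ol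
Product: 25 (1R,5R)-5-[(tert-butyldimethylsilyl)oxy]-3-methyl-1-[(triethylsilyl)oxy]-1-[(trimethylsilyl)ethynyl]cyclopent-2-ene
Conditions: Et3SiOTf, 2,6-lutidine, CH2Cl2, −78 → 0 °C
Reagents that add atoms: triethylsilyl trifluoromethanesulfonate, CC[Si](CC)(CC)OS(=O)(=O)C(F)(F)F
Why: O-Silylation of the hindered tertiary propargylic alcohol with the silyl triflate protects it through ozonolysis, aldol closure and coupling.

Step 16
Reactants: 25 (1R,5R)-5-[(tert-butyldimethylsilyl)oxy]-3-methyl-1-[(triethylsilyl)oxy]-1-[(trimethylsilyl)ethynyl]cyclopent-2-ene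
Product: 27 (2R,3R)-3-[(tert-butyldimethylsilyl)oxy]-5-oxo-2-[(triethylsilyl)oxy]-2-[(trimethylsilyl)ethynyl]hexanal, via ozonide 26 (not isolated)
Conditions: O3, CH2Cl2, −78 °C (Sudan red 7B end point); then PPh3, −78 °C → rt
Reagents that add atoms: ozone, [O-][O+]=O
Why: Ozonolysis: the electron-rich trisubstituted cyclopentene reacts far faster than the silyl-capped alkyne, and reductive work-up opens the five-membered ring to the 1,5-keto-aldehyde.

Step 17
Reactants: 27 (2R,3R)-3-[(tert-butyldimethylsilyl)oxy]-5-oxo-2-[(triethylsilyl)oxy]-2-[(trimethylsilyl)ethynyl]hexanal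
Product: 29 (4R,5R)-5-[(tert-butyldimethylsilyl)oxy]-4-[(triethylsilyl)oxy]-4-[(trimethylsilyl)ethynyl]cyclohex-2-en-1-one, via aldol adduct 28 (not isolated)
Conditions: piperidine (0.3 equiv), AcOH (0.3 equiv), toluene (0.02 M), 50 °C
Reagents that add atoms: none
Why: Intramolecular aldol condensation (6-enolexo): the methyl-ketone enamine/enol adds to the non-enolisable α-quaternary aldehyde and the adduct dehydrates (E1cB), closing the six-membered ring without touching C4 or C5.

Step 18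
Reactants: 29 (4R,5R)-5-[(tert-butyldimethylsilyl)oxy]-4-[(triethylsilyl)oxy]-4-[(trimethylsilyl)ethynyl]cyclohex-2-en-1-one
Product: 30 (4R,5R)-5-[(tert-butyldimethylsilyl)oxy]-2-iodo-4-[(triethylsilyl)oxy]-4-[(trimethylsilyl)ethynyl]cyclohex-2-en-1-one
Conditions: I2, pyridine, CH2Cl2, 0 °C → rt
Reagents that add atoms: iodine, II
Why: Johnson α-iodination of the enone (pyridine conjugate addition, iodination of the enolate, elimination), as known for 4,4-disubstituted cyclohexenones.

Step 19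
Reactants: 30 (4R,5R)-5-[(tert-butyldimethylsilyl)oxy]-2-iodo-4-[(triethylsilyl)oxy]-4-[(trimethylsilyl)ethynyl]cyclohex-2-en-1-one; 12 (2E,4R)-2,4-dimethyloct-2-enamide
Product: 31 (2E,4R)-N-[(3R,4R)-4-[(tert-butyldimethylsilyl)oxy]-6-oxo-3-[(triethylsilyl)oxy]-3-[(trimethylsilyl)ethynyl]cyclohex-1-en-1-yl]-2,4-dimethyloct-2-enamide
Conditions: CuI (10 mol %), N,N'-dimethylethylenediamine (20 mol %), Cs2CO3, THF, 50 °C
Reagents that add atoms: none
Why: Copper-catalysed Goldberg–Buchwald amidation of the vinyl iodide with the primary amide forms the enamide C–N bond; the silyl cap keeps the alkyne away from copper.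

Step 20
Reactants: 31 (2E,4R)-N-[(3R,4R)-4-[(tert-butyldimethylsilyl)oxy]-6-oxo-3-[(triethylsilyl)oxy]-3-[(trimethylsilyl)ethynyl]cyclohex-1-en-1-yl]-2,4-dimethyloct-2-enamide
Product: 32 (2E,4R)-N-[(3R,4R)-3-ethynyl-3,4-dihydroxy-6-oxocyclohex-1-en-1-yl]-2,4-dimethyloct-2-enamide
Conditions: Bu4NF/AcOH (1:1, 6 equiv), THF, 0 °C → rt
Reagents that add atoms: none
Why: Fluoride-mediated desilylation, buffered with acetic acid to suppress retro-aldol and β-elimination, removes the C-silyl and both O-silyl groups.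

Step 21
Reactants: 32 (2E,4R)-N-[(3R,4R)-3-ethynyl-3,4-dihydroxy-6-oxocyclohex-1-en-1-yl]-2,4-dimethyloct-2-enamide
Product: 33 (2E,4R)-N-[(3R,4R)-3,4-dihydroxy-6-oxo-3-[(E)-2-(tributylstannyl)ethenyl]cyclohex-1-en-1-yl]-2,4-dimethyloct-2-enamide
Conditions: Bu3SnH, PdCl2(PPh3)2 (3 mol %), THF, 0 °C
Reagents that add atoms: tributyltin hydride, CCCC[SnH](CCCC)CCCC
Why: Palladium-catalysed syn-hydrostannylation of the terminal alkyne puts tin at the unhindered terminus, distal to the quaternary carbinol, giving the E-vinylstannane much faster than any enone reduction.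

Step 22
Reactants: 33 (2E,4R)-N-[(3R,4R)-3,4-dihydroxy-6-oxo-3-[(E)-2-(tributylstannyl)ethenyl]cyclohex-1-en-1-yl]-2,4-dimethyloct-2-enamide; 20 (2E,4E)-5-bromo-N-(2-hydroxy-5-oxocyclopent-1-en-1-yl)penta-2,4-dienamide
Product: 34 (2E,4R)-N-[(3S,4R)-3,4-dihydroxy-3-[(1E,3E,5E)-7-[(2-hydroxy-5-oxocyclopent-1-en-1-yl)amino]-7-oxohepta-1,3,5-trien-1-yl]-6-oxocyclohex-1-en-1-yl]-2,4-dimethyloct-2-enamide (target)
Conditions: PdCl2(MeCN)2 (10 mol %), DMF, rt, dark
Reagents that add atoms: none
Why: Stille cross-coupling joins the E-vinylstannane and the E,E-bromodiene with retention of both geometries, completing the all-E triene under neutral conditions that the free diol, enamide and enol tolerate.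

## Compound list

1 | (R)-4-benzyloxazolidin-2-one | O=C1N[C@H](Cc2ccccc2)CO1 | starting material
2 | hexanoyl chloride | CCCCCC(Cl)=O | starting material
3 | (R)-4-benzyl-3-hexanoyloxazolidin-2-one | CCCCCC(=O)N1[C@H](Cc2ccccc2)COC1=O | intermediate
4 | sodium Z-enolate of 3 (not isolated) | CCCC/C=C(\[O-])N1[C@H](Cc2ccccc2)COC1=O.[Na+] | intermediate
5 | (R)-4-benzyl-3-[(R)-2-methylhexanoyl]oxazolidin-2-one | CCCC[C@@H](C)C(=O)N1[C@H](Cc2ccccc2)COC1=O | intermediate
6 | (R)-2-methylhexan-1-ol | CCCC[C@@H](C)CO | intermediate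
7 | ethyl 2-(triphenylphosphoranylidene)propanoate | CCOC(=O)C(C)=P(c1ccccc1)(c1ccccc1)c1ccccc1 | starting material
8 | (R)-2-methylhexanal (not isolated) | CCCC[C@@H](C)C=O | intermediate
9 | ethyl (2E,4R)-2,4-dimethyloct-2-enoate | CCCC[C@@H](C)/C=C(\C)C(=O)OCC | intermediate
10 | (2E,4R)-2,4-dimethyloct-2-enoic acid | CCCC[C@@H](C)/C=C(\C)C(=O)O | intermediate
11 | 1-[(2E,4R)-2,4-dimethyloct-2-enoyl]imidazole (not isolated) | CCCC[C@@H](C)/C=C(\C)C(=O)n1ccnc1 | intermediate
12 | (2E,4R)-2,4-dimethyloct-2-enamide | CCCC[C@@H](C)/C=C(\C)C(N)=O | intermediate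
13 | cyclopentane-1,3-dione | O=C1CCC(=O)C1 | starting material
14 | 2-(hydroxyimino)cyclopentane-1,3-dione | O=C1CCC(=O)C1=NO | intermediate
15 | 2-amino-3-hydroxycyclopent-2-en-1-one hydrochloride | Cl.NC1=C(O)CCC1=O | intermediate
16 | glutaconaldehyde potassium salt (E,E) | [K+].[O-]/C=C/C=C/C=O | starting material
17 | (2E,4E)-5-bromopenta-2,4-dienal | O=C/C=C/C=C/Br | intermediate
18 | (2E,4E)-5-bromopenta-2,4-dienoic acid | OC(=O)/C=C/C=C/Br | intermediate
19 | (2E,4E)-5-bromopenta-2,4-dienoyl chloride (not isolated) | ClC(=O)/C=C/C=C/Br | intermediate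
20 | (2E,4E)-5-bromo-N-(2-hydroxy-5-oxocyclopent-1-en-1-yl)penta-2,4-dienamide | O=C(/C=C/C=C/Br)NC1=C(O)CCC1=O | intermediate
21 | (R)-4-[(tert-butyldimethylsilyl)oxy]cyclopent-2-en-1-one | O=C1C=C[C@H](O[Si](C)(C)C(C)(C)C)C1 | starting material
22 | (4R)-4-[(tert-butyldimethylsilyl)oxy]-1-methylcyclopent-2-en-1-ol (C1 epimers) | CC1(O)C=C[C@H](O[Si](C)(C)C(C)(C)C)C1 | intermediate
23 | (R)-5-[(tert-butyldimethylsilyl)oxy]-3-methylcyclopent-2-en-1-one | CC1=CC(=O)[C@H](O[Si](C)(C)C(C)(C)C)C1 | intermediate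
24 | (1R,5R)-5-[(tert-butyldimethylsilyl)oxy]-3-methyl-1-[(trimethylsilyl)ethynyl]cyclopent-2-en-1-ol (cis O,O) | CC1=C[C@@](O)(C#C[Si](C)(C)C)[C@H](O[Si](C)(C)C(C)(C)C)C1 | intermediate
25 | (1R,5R)-5-[(tert-butyldimethylsilyl)oxy]-3-methyl-1-[(triethylsilyl)oxy]-1-[(trimethylsilyl)ethynyl]cyclopent-2-ene | CC1=C[C@@](O[Si](CC)(CC)CC)(C#C[Si](C)(C)C)[C@H](O[Si](C)(C)C(C)(C)C)C1 | intermediate
26 | ozonide (bridged 1,2,4-trioxolane) of 25 (not isolated) | CC12C[C@@H](O[Si](C)(C)C(C)(C)C)[C@](O[Si](CC)(CC)CC)(C#C[Si](C)(C)C)C(OO1)O2 | intermediate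
27 | (2R,3R)-3-[(tert-butyldimethylsilyl)oxy]-5-oxo-2-[(triethylsilyl)oxy]-2-[(trimethylsilyl)ethynyl]hexanal | O=C[C@@](O[Si](CC)(CC)CC)(C#C[Si](C)(C)C)[C@H](O[Si](C)(C)C(C)(C)C)CC(C)=O | intermediate
28 | (3RS,4S,5R)-5-[(tert-butyldimethylsilyl)oxy]-3-hydroxy-4-[(triethylsilyl)oxy]-4-[(trimethylsilyl)ethynyl]cyclohexan-1-one (aldol adduct, not isolated) | O=C1CC(O)[C@@](O[Si](CC)(CC)CC)(C#C[Si](C)(C)C)[C@H](O[Si](C)(C)C(C)(C)C)C1 | intermediate
29 | (4R,5R)-5-[(tert-butyldimethylsilyl)oxy]-4-[(triethylsilyl)oxy]-4-[(trimethylsilyl)ethynyl]cyclohex-2-en-1-one | O=C1C=C[C@@](O[Si](CC)(CC)CC)(C#C[Si](C)(C)C)[C@H](O[Si](C)(C)C(C)(C)C)C1 | intermediate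
30 | (4R,5R)-5-[(tert-butyldimethylsilyl)oxy]-2-iodo-4-[(triethylsilyl)oxy]-4-[(trimethylsilyl)ethynyl]cyclohex-2-en-1-one | O=C1C(I)=C[C@@](O[Si](CC)(CC)CC)(C#C[Si](C)(C)C)[C@H](O[Si](C)(C)C(C)(C)C)C1 | intermediate
31 | (2E,4R)-N-[(3R,4R)-4-[(tert-butyldimethylsilyl)oxy]-6-oxo-3-[(triethylsilyl)oxy]-3-[(trimethylsilyl)ethynyl]cyclohex-1-en-1-yl]-2,4-dimethyloct-2-enamide | CCCC[C@@H](C)/C=C(\C)C(=O)NC1=C[C@@](O[Si](CC)(CC)CC)(C#C[Si](C)(C)C)[C@H](O[Si](C)(C)C(C)(C)C)CC1=O | intermediate
32 | (2E,4R)-N-[(3R,4R)-3-ethynyl-3,4-dihydroxy-6-oxocyclohex-1-en-1-yl]-2,4-dimethyloct-2-enamide | CCCC[C@@H](C)/C=C(\C)C(=O)NC1=C[C@@](O)(C#C)[C@H](O)CC1=O | intermediate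
33 | (2E,4R)-N-[(3R,4R)-3,4-dihydroxy-6-oxo-3-[(E)-2-(tributylstannyl)ethenyl]cyclohex-1-en-1-yl]-2,4-dimethyloct-2-enamide | CCCC[C@@H](C)/C=C(\C)C(=O)NC1=C[C@@](O)(/C=C/[Sn](CCCC)(CCCC)CCCC)[C@H](O)CC1=O | intermediate
34 | (2E,4R)-N-[(3S,4R)-3,4-dihydroxy-3-[(1E,3E,5E)-7-[(2-hydroxy-5-oxocyclopent-1-en-1-yl)amino]-7-oxohepta-1,3,5-trien-1-yl]-6-oxocyclohex-1-en-1-yl]-2,4-dimethyloct-2-enamide | CCCC[C@@H](C)/C=C(\C)C(=O)NC1=C[C@@](O)(/C=C/C=C/C=C/C(=O)NC2=C(O)CCC2=O)[C@H](O)CC1=O | target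

## Step count and risks

Total step count: 22.
Longest linear sequence: 11 steps (steps 12–22, from 21), half of the total. The upper amide branch is 6 steps and joins at step 19; the lower branch is 5 steps and joins at step 22.

The three steps most likely to fail:

Step 17 (aldol condensation). The amine catalyst may instead trigger β-elimination of the C5 silyloxy group or stall at the aldol stage. The fallback separates C–C bond formation from dehydration. It sets out from keto-aldehyde 27, which is cyclised with L-proline (30 mol %) in DMSO at rt to the aldol 28, this time isolated as a mixture of carbinol epimers. Treatment with MsCl and Et3N in CH2Cl2 at −20 °C gives the (4R,5R)-mesylate of aldol 28, F1, in which the sulfonate is by far the best leaving group. It is eliminated on warming to 0 °C with DBU, and the fallback comes back to the route at enone 29.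

Step 19 (copper-catalysed amidation). The carbonate base at 50 °C may eliminate the β-silyloxy group, or the hindered, electron-poor iodoenone may couple sluggishly with the unsaturated amide. The fallback forms the C–N bond with an ammonia surrogate and acylates afterwards. It sets out from iodoenone 30, which is coupled with benzophenone imine (Pd2(dba)3, Xantphos, Cs2CO3, toluene, 60 °C) to give the (4R,5R)-2-[(diphenylmethylene)amino]enone F2. Aqueous citric acid in THF releases the (4R,5R)-2-aminoenone F3. This is acylated with (2E,4R)-2,4-dimethyloct-2-enoyl chloride F4 (from acid 10 with (COCl)2 and cat. DMF) in CH2Cl2 with pyridine and DMAP, and the fallback comes back to the route at amide 31.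

Step 20 (global desilylation). The hindered secondary silyl ether may resist buffered fluoride, or the freed β-hydroxy ketone may dehydrate before the next two steps. The fallback keeps both O-silyl groups until after the coupling. It sets out from 31: AgNO3 (20 mol %) in acetone/H2O at rt removes only the alkynyl silyl group and gives the O-protected terminal alkyne F5. Hydrostannylation (Bu3SnH, PdCl2(PPh3)2, THF, 0 °C) gives the O-protected E-vinylstannane F6. Stille coupling with 20 (PdCl2(MeCN)2, DMF, rt) gives the bis-silyl ether of the target F7. HF·pyridine buffered with pyridine in THF at 0 °C removes both silyl ethers, and the fallback comes back to the route at target 34.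

## Further compounds

F1 | step 17 | (3RS,4R,5R)-5-[(tert-butyldimethylsilyl)oxy]-1-oxo-4-[(triethylsilyl)oxy]-4-[(trimethylsilyl)ethynyl]cyclohexan-3-yl methanesulfonate | O=C1CC(OS(C)(=O)=O)[C@@](O[Si](CC)(CC)CC)(C#C[Si](C)(C)C)[C@H](O[Si](C)(C)C(C)(C)C)C1
F2 | step 19 | (4R,5R)-5-[(tert-butyldimethylsilyl)oxy]-2-[(diphenylmethylene)amino]-4-[(triethylsilyl)oxy]-4-[(trimethylsilyl)ethynyl]cyclohex-2-en-1-one | O=C1C(N=C(c2ccccc2)c2ccccc2)=C[C@@](O[Si](CC)(CC)CC)(C#C[Si](C)(C)C)[C@H](O[Si](C)(C)C(C)(C)C)C1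
F3 | step 19 | (4R,5R)-2-amino-5-[(tert-butyldimethylsilyl)oxy]-4-[(triethylsilyl)oxy]-4-[(trimethylsilyl)ethynyl]cyclohex-2-en-1-one | NC1=C[C@@](O[Si](CC)(CC)CC)(C#C[Si](C)(C)C)[C@H](O[Si](C)(C)C(C)(C)C)CC1=O
F4 | step 19 | (2E,4R)-2,4-dimethyloct-2-enoyl chloride | CCCC[C@@H](C)/C=C(\C)C(Cl)=O
F5 | step 20 | (2E,4R)-N-[(3R,4R)-4-[(tert-butyldimethylsilyl)oxy]-3-ethynyl-6-oxo-3-[(triethylsilyl)oxy]cyclohex-1-en-1-yl]-2,4-dimethyloct-2-enamide | CCCC[C@@H](C)/C=C(\C)C(=O)NC1=C[C@@](O[Si](CC)(CC)CC)(C#C)[C@H](O[Si](C)(C)C(C)(C)C)CC1=O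
F6 | step 20 | (2E,4R)-N-[(3R,4R)-4-[(tert-butyldimethylsilyl)oxy]-6-oxo-3-[(triethylsilyl)oxy]-3-[(E)-2-(tributylstannyl)ethenyl]cyclohex-1-en-1-yl]-2,4-dimethyloct-2-enamide | CCCC[C@@H](C)/C=C(\C)C(=O)NC1=C[C@@](O[Si](CC)(CC)CC)(/C=C/[Sn](CCCC)(CCCC)CCCC)[C@H](O[Si](C)(C)C(C)(C)C)CC1=O
F7 | step 20 | (2E,4R)-N-[(3S,4R)-4-[(tert-butyldimethylsilyl)oxy]-3-[(1E,3E,5E)-7-[(2-hydroxy-5-oxocyclopent-1-en-1-yl)amino]-7-oxohepta-1,3,5-trien-1-yl]-6-oxo-3-[(triethylsilyl)oxy]cyclohex-1-en-1-yl]-2,4-dimethyloct-2-enamide | CCCC[C@@H](C)/C=C(\C)C(=O)NC1=C[C@@](O[Si](CC)(CC)CC)(/C=C/C=C/C=C/C(=O)NC2=C(O)CCC2=O)[C@H](O[Si](C)(C)C(C)(C)C)CC1=O
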